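The plan rests on cutting C9–C11 and C8–C17 in ring B, where C8 (methyl C17), C9 (chain C11–C16) and quaternary C10 (methyl C20, ring A carbon C1) stand side by side. This leads to a flat, mirror-symmetric 4-methyl-4-(2-methoxycarbonylethyl)cyclohexa-2,5-dienone whose carbonyl carbon is C7. In one operation a chiral copper catalyst adds the ketal-protected side-chain Grignard reagent to one enantiotopic enone arm and the enolate is methylated. This fixes C9 and C8 and turns C10 into a stereocentre. The surviving enone arm later receives C4/C19, a Dieckmann reaction closes ring A, osmylation sets the 2,3-diol, and the C7 oxygen finally leaves to give C7=C8.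

Key step: step 5

**Conventions:** Labdane numbering is used for every intermediate (dienone carbonyl = C7, quaternary carbon = C10, ester arm = C1–C3). "C20 face" is the ring face that carries the C20 methyl and "H5 face" is the opposite one. The target is (2S,3R,4S,5S,9R,10S) and 13E. Its C9 chain and C19 formyl group lie on the C20 face. H5, H9, C18 and both acetoxy groups lie on the H5 face.

**Assumption:** The sense of induction of the ferrocenyl diphosphine on this dienone cannot be predicted safely. The ligand enantiomer that leads to (8R,9R,10R)-14 is therefore to be fixed in a first run by correlation. Both enantiomers are commercial.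

**Design points:**
- (a) A carbon nucleophile would enter C5 of 14 anti to C20 and trans to the chain, which is the face that leads to a cis-decalin. Carbon is therefore added first, the enone is restored, and hydride is added last.
- (b) Any addition at C5 leaves the C6=C7 enolate, so C7=C8 is made by anti elimination of an axial C7 alcohol.
- (c) The cis-diol lies on the open H5 face and is made by osmylation of a C2=C3 alkene while ring B is still saturated.
- (d) The two esters are differentiated (methyl at C3, tert-butyl at C19) so that the Dieckmann closure has only one direction.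

Step 1
Reactants: 1 propanal; 2 methyl acrylate
Product: 5 methyl 4-methyl-5-oxopentanoate (racemic), via propenylpyrrolidine enamine 3 (not isolated), via adduct enamine 4 (not isolated)
Conditions: pyrrolidine (1.0 equiv), K2CO3, Et2O, 0 °C; then 2, MeCN, reflux; then AcOH/H2O, reflux
Reagents that add atoms: water, O
Why: Stork enamine Michael addition, in which the nucleophilic β-carbon of enamine 3 adds to the acrylate and hydrolysis of 4 returns the aldehyde, whose racemic stereocentre is erased in step 3.

Step 2
Reactants: 5 methyl 4-methyl-5-oxopentanoate; 6 methyl vinyl ketone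
Product: 8 methyl 3-(1-methyl-4-oxocyclohex-2-en-1-yl)propanoate (racemic), via keto aldehyde 7 (not isolated)
Conditions: H2SO4 (cat.), toluene, 45 °C, then reflux with water separator
Reagents that add atoms: none
Why: Acid-catalysed Robinson annulation, in which the enol of the α-branched aldehyde adds to the enone to create the quaternary carbon (later C10) and the methyl ketone of 7 condenses with the now non-enolisable aldehyde, so only one cyclohexenone can form.

Step 3
Reactants: 8 methyl 3-(1-methyl-4-oxocyclohex-2-en-1-yl)propanoate
Product: 9 methyl 3-(1-methyl-4-oxocyclohexa-2,5-dien-1-yl)propanoate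
Conditions: DDQ (1.3 equiv), 1,4-dioxane, reflux
Reagents that add atoms: none
Why: Quinone dehydrogenation of a 4,4-disubstituted cyclohexenone through hydride abstraction from its enol, which cannot aromatise because C10 is quaternary and gives the mirror-symmetric dienone.

Step 4
Reactants: 10 2-(2-bromoethyl)-2-methyl-1,3-dioxolane
Product: 11 [2-(2-methyl-1,3-dioxolan-2-yl)ethyl]magnesium bromide (used as solution)
Conditions: Mg turnings (I2 crystal), Et2O, 15–25 °C
Reagents that add atoms: magnesium, [Mg]
Why: Grignard reagent formation by magnesium insertion into a primary bromide, with the ketal inert as long as the solution is kept at or below room temperature, where intramolecular attack on the ketal carbon does not compete.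

Step 5
Reactants: 9 methyl 3-(1-methyl-4-oxocyclohexa-2,5-dien-1-yl)propanoate; 11 [2-(2-methyl-1,3-dioxolan-2-yl)ethyl]magnesium bromide; 12 iodomethane
Product: 14 methyl 3-[(1R,5R,6R)-1,5-dimethyl-6-[2-(2-methyl-1,3-dioxolan-2-yl)ethyl]-4-oxocyclohex-2-en-1-yl]propanoate, via bromomagnesium dienolate 13 (not isolated)
Conditions: CuBr·SMe2 (5 mol %), TaniaPhos-type ferrocenyl diphosphine (6 mol %), t-BuOMe, −78 °C, 11 (1.1 equiv) added over 2 h; then 12 (5 equiv), DMPU, −78 → 0 °C
Reagents that add atoms: none
Why: The diphosphine–CuBr complex is alkylated by 11, binds one enantiotopic C=C of 9 as a π-complex while magnesium activates the carbonyl, passes through a trivalent copper σ-alkyl species at the β-carbon and reductively eliminates to form C9–C11, after which enolate 13 is C-methylated at C8 by SN2 attack on 12 once DMPU loosens its aggregates. The closest known reaction type is the copper-catalysed enantioselective conjugate addition of organomagnesium or organozinc reagents to cyclic enones and to 4,4-disubstituted cyclohexadienones combined with tandem enolate alkylation, and no ring is closed. C9 is set by the ligand, which dictates the alkene face that copper binds; C10 becomes stereogenic because only one arm reacts, and its cis relation to C9 requires copper to approach the ring face bearing the small C20 methyl rather than the CH2CH2CO2Me arm, a preference that the large ligand sphere sitting over C10 should amplify; C8 is set by methylation anti to the new chain, can be equilibrated to this trans arrangement and later becomes sp2. The step needs 1,4- over 1,2-addition, ester tolerance and mono-addition: copper catalysis at −78 °C with slow addition of a small excess of 11 secures the first two, and the product stays masked as enolate 13 until the Grignard reagent is spent, which secures the third. The methyl ester is kept on purpose because C3 must later be the better acyl acceptor of two esters, and any C10 epimer is removed by chromatography at this stage.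

Step 6
Reactants: 15 tert-butyl acetate
Product: 17 1-tert-butoxy-1-(tert-butyldimethylsilyloxy)ethene, via lithium ester enolate 16 (not isolated)
Conditions: LiN(i-Pr)2, THF, −78 °C; TBSCl, DMPU, −78 → 23 °C
Reagents that add atoms: tert-butyldimethylsilyl chloride, CC(C)(C)[Si](C)(C)Cl
Why: O-silylation of a lithium ester enolate, in which the bulky chlorosilane in the presence of DMPU reacts at oxygen rather than carbon to give the ketene silyl acetal.

Step 7
Reactants: 14 key-step enone; 17 1-tert-butoxy-1-(tert-butyldimethylsilyloxy)ethene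
Product: 18 C6=C7 TBS enol ether carrying CH2CO2t-Bu at C5 on the face opposite C20
Conditions: 17 (2 equiv), LiClO4 (3 M in Et2O), 23 °C
Reagents that add atoms: none
Why: Mukaiyama–Michael addition in concentrated ethereal LiClO4, a medium mild enough for the ketal and known to drive ketene silyl acetals onto hindered β-carbons with silyl transfer to the enolate oxygen; the nucleophile should enter C5 anti to the pseudoaxial C20 methyl and trans to the C9 chain, the wrong face for a trans-decalin, so this stereocentre is erased in step 8.

Step 8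
Reactants: 18 TBS enol ether
Product: 19 C5-substituted enone (C5=C6–C7=O) with CH2CO2t-Bu on C5
Conditions: Pd(OAc)2 (1.05 equiv), MeCN, 23–40 °C
Reagents that add atoms: none
Why: Saegusa–Ito oxidation, in which the regiodefined C6=C7 silyl enol ether gives an oxa-π-allyl palladium species that loses the C5 hydrogen by β-hydride elimination, so the enone is regenerated only towards C5.

Step 9
Reactants: 19 C5-substituted enone
Product: 20 keto diester with H5 on the face opposite C20
Conditions: Cu(OAc)2·H2O (5 mol %), 1,2-(Ph2P)2C6H4 (5 mol %), (EtO)2MeSiH (2 equiv), t-BuOH (2 equiv), toluene, 23 °C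
Reagents that add atoms: none
Why: Copper hydride conjugate reduction, in which hydride follows the same intrinsic bias (axial attack anti to the C20 methyl and trans to the C9 chain) and so places H5 opposite C20 and leaves C4 equatorial and cis to the chain, as the trans-decalin requires, while C8 keeps its equatorial methyl.

Step 10
Reactants: 20 keto diester
Product: 21 axial C7 alcohol (OH on the H5 face and cis to C17)
Conditions: LiBH(s-Bu)3, THF, −78 °C; then H2O2, pH 7 buffer, 0 °C
Reagents that add atoms: none
Why: Bulky trialkylborohydride reduction, in which equatorial attack on the conformationally biased 2-methylcyclohexanone unit gives the axial alcohol cis to the equatorial C17 methyl, leaves both esters untouched at −78 °C and removes the enolisable ketone before the Dieckmann step.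

Step 11
Reactants: 21 axial C7 alcohol
Product: 22 C7 TBS ether diester
Conditions: TBSOTf, 2,6-lutidine, CH2Cl2, −78 → 0 °C
Reagents that add atoms: tert-butyldimethylsilyl triflate, CC(C)(C)[Si](C)(C)OS(=O)(=O)C(F)(F)F
Why: Silyl ether formation with a silyl triflate and a hindered pyridine base, reactive enough for the axial secondary alcohol and without change at any stereocentre.

Step 12
Reactants: 22 C7 TBS ether diester; 12 iodomethane
Product: 24 trans-decalin 3-ketone with equatorial C18 methyl plus axial C19 tert-butyl ester at C4, via potassium keto ester enolate 23 (not isolated)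
Conditions: KOt-Bu (1.1 equiv), THF, 0 → 23 °C; then 12 (3 equiv), 0 → 23 °C
Reagents that add atoms: none
Why: Dieckmann condensation with alkylation in the same flask, in which under reversible deprotonation only the C4 enolate meets a reactive (methyl) ester while the tert-butyl ester is a poor acceptor, so C3–C4 forms between two equatorial arms to give the trans-decalin and enolate 23 is methylated on the face opposite the axial C20 methyl, placing C18 equatorial and C19 axial.

Step 13
Reactants: 24 3-keto ester
Product: 26 C2=C3 enol triflate, via potassium enolate 25 (not isolated)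
Conditions: KN(SiMe3)2, THF, −78 °C; PhNTf2, −78 → 0 °C
Reagents that add atoms: N-phenylbis(trifluoromethanesulfonimide), O=S(=O)(N(c1ccccc1)S(=O)(=O)C(F)(F)F)C(F)(F)F
Why: Enolate triflation, which gives a single enol triflate because C4 is quaternary and the ketone can enolise only towards C2.

Step 14
Reactants: 26 enol triflate
Product: 27 C2=C3 alkene with axial C19 tert-butyl ester
Conditions: Pd(OAc)2 (5 mol %), PPh3 (10 mol %), HCO2H, Et3N, DMF, 60 °C
Reagents that add atoms: none
Why: Palladium-catalysed formate reduction of an enol triflate (oxidative addition to zerovalent palladium, formate exchange, decarboxylation, reductive elimination), which leaves ester, ketal and silyl ether untouched.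

Step 15
Reactants: 27 alkene ester
Product: 28 C19 primary alcohol
Conditions: LiAlH4, THF, reflux; aqueous work-up
Reagents that add atoms: none
Why: Aluminium hydride reduction of the hindered ester to the neopentyl alcohol, placed here because no acetate or side-chain ester is yet present.

Step 16
Reactants: 28 C19 alcohol ketal
Product: 29 C13 methyl ketone
Conditions: PPTS, acetone/H2O, 50 °C
Reagents that add atoms: water, O
Why: Acid-catalysed ketal hydrolysis under conditions that a hindered secondary TBS ether tolerates, with no stereocentre affected.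

Step 17
Reactants: 29 C13 methyl ketone; 30 tert-butyl diethylphosphonoacetate
Product: 32 (13E)-tert-butyl enoate, via sodium phosphonate anion 31 (not isolated)
Conditions: 30, NaH, THF, 0 °C; then 29, 0 → 40 °C
Reagents that add atoms: none
Why: Horner–Wadsworth–Emmons olefination of the methyl ketone, in which the bulky tert-butyl phosphonoacetate favours the E-alkene (C12 trans to C15), the Z isomer is removed by chromatography and the weakly basic anion leaves the free neopentyl alcohol alone.

Step 18
Reactants: 32 enoate alcohol
Product: 33 C19 aldehyde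
Conditions: Dess–Martin periodinane, CH2Cl2, 0 → 23 °C
Reagents that add atoms: none
Why: Dess–Martin oxidation of the only free alcohol to the non-enolisable axial aldehyde.

Step 19
Reactants: 33 C19 aldehyde
Product: 34 2,3-cis-diol (both OH on the H5 face)
Conditions: OsO4 (3 mol %), NMO (1.1 equiv), acetone/H2O, 0 → 23 °C
Reagents that add atoms: N-methylmorpholine N-oxide, C[N+]1([O-])CCOCC1; water, O (both oxygens are passed on through OsO4)
Why: Catalytic osmium tetroxide dihydroxylation with an amine N-oxide, which adds suprafacially to the electron-richer C2=C3 alkene rather than to the conjugated trisubstituted enoate and from the face opposite the axial C20 methyl and C19 formyl groups, setting C2 (equatorial OH) and C3 (axial OH) together while ring B still holds no alkene.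

Step 20
Reactants: 34 diol
Product: 35 2,3-diacetate
Conditions: Ac2O, pyridine, DMAP (cat.), 23 °C
Reagents that add atoms: acetic anhydride, CC(=O)OC(C)=O
Why: DMAP-catalysed acetylation of both secondary alcohols with retention of configuration.

Step 21
Reactants: 35 diacetate TBS ether
Product: 36 free axial C7 alcohol
Conditions: HF·pyridine, THF, 0 → 23 °C
Reagents that add atoms: none
Why: Fluoride-mediated silyl ether cleavage in a buffered acidic medium that spares acetates, aldehyde and tert-butyl ester.

Step 22
Reactants: 36 C7 alcohol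
Product: 38 C7=C8 alkene tert-butyl ester, via C7 dichlorophosphate 37 (not isolated)
Conditions: POCl3, pyridine, 0 → 50 °C
Reagents that add atoms: none
Why: Dehydration by anti (E2) elimination of the axial dichlorophosphate, for which H8 and H6 on the C20 face are both antiperiplanar but loss of H8 gives the trisubstituted alkene and H6 is shielded by the two syn-axial groups C19 and C20, so C7=C8 should prevail.

Step 23
Reactants: 38 tert-butyl ester
Product: 40 target acid CNP0273594.1, via trimethylsilyl ester 39 (not isolated)
Conditions: TMSOTf, 2,6-lutidine, CH2Cl2, 0 °C; then aqueous work-up at pH 5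
Reagents that add atoms: none
Why: Silyl triflate-mediated tert-butyl ester cleavage (loss of isobutene from the silylated ester) followed by hydrolysis of 39 on work-up, a non-protic method chosen so that the C7=C8 alkene does not migrate and the acetates stay.

**Compound list**

1 | propanal | CCC=O | starting material
2 | methyl acrylate | C=CC(=O)OC | starting material
3 | 1-[(E)-prop-1-en-1-yl]pyrrolidine | C/C=C/N1CCCC1 | intermediate
4 | methyl 4-methyl-5-(pyrrolidin-1-yl)pent-4-enoate | COC(=O)CCC(C)=CN1CCCC1 | intermediate
5 | methyl 4-methyl-5-oxopentanoate (racemic) | COC(=O)CCC(C)C=O | intermediate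
6 | methyl vinyl ketone | CC(=O)C=C | starting material
7 | methyl 4-formyl-4-methyl-7-oxooctanoate (racemic) | COC(=O)CCC(C)(C=O)CCC(C)=O | intermediate
8 | methyl 3-(1-methyl-4-oxocyclohex-2-en-1-yl)propanoate (racemic) | COC(=O)CCC1(C)CCC(=O)C=C1 | intermediate
9 | methyl 3-(1-methyl-4-oxocyclohexa-2,5-dien-1-yl)propanoate | COC(=O)CCC1(C)C=CC(=O)C=C1 | intermediate
10 | 2-(2-bromoethyl)-2-methyl-1,3-dioxolane | CC1(CCBr)OCCO1 | starting material
11 | [2-(2-methyl-1,3-dioxolan-2-yl)ethyl]magnesium bromide | CC1(CC[Mg]Br)OCCO1 | intermediate
12 | iodomethane | CI | starting material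
13 | bromomagnesium dienolate (C7–O, C7=C8, C5=C6; C9 chain cis to C20) | COC(=O)CC[C@@]1(C)[C@H](CCC2(C)OCCO2)C=C(O[Mg]Br)C=C1 | intermediate
14 | methyl 3-[(1R,5R,6R)-1,5-dimethyl-6-[2-(2-methyl-1,3-dioxolan-2-yl)ethyl]-4-oxocyclohex-2-en-1-yl]propanoate (chain cis to C20, C17 trans to chain) | COC(=O)CC[C@@]1(C)[C@H](CCC2(C)OCCO2)[C@@H](C)C(=O)C=C1 | intermediate
15 | tert-butyl acetate | CC(=O)OC(C)(C)C | starting material
16 | lithium enolate of tert-butyl acetate | C=C(O[Li])OC(C)(C)C | intermediate
17 | 1-tert-butoxy-1-(tert-butyldimethylsilyloxy)ethene | C=C(OC(C)(C)C)O[Si](C)(C)C(C)(C)C | intermediate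
18 | C6=C7 TBS enol ether, CH2CO2t-Bu at C5 on the face opposite C20 | COC(=O)CC[C@@]1(C)[C@H](CCC2(C)OCCO2)[C@@H](C)C(O[Si](C)(C)C(C)(C)C)=C[C@H]1CC(=O)OC(C)(C)C | intermediate
19 | C5=C6–C7=O enone with CH2CO2t-Bu on C5 | COC(=O)CC[C@@]1(C)[C@H](CCC2(C)OCCO2)[C@@H](C)C(=O)C=C1CC(=O)OC(C)(C)C | intermediate
20 | C7 ketone; C4 unit, C9 chain and C20 on one face, C1 arm, C17 and H5 on the other | COC(=O)CC[C@@]1(C)[C@H](CCC2(C)OCCO2)[C@@H](C)C(=O)C[C@@H]1CC(=O)OC(C)(C)C | intermediate
21 | axial C7 alcohol (OH on the H5 face, cis to C17) | COC(=O)CC[C@@]1(C)[C@H](CCC2(C)OCCO2)[C@@H](C)[C@@H](O)C[C@@H]1CC(=O)OC(C)(C)C | intermediate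
22 | C7 TBS ether of 21 | COC(=O)CC[C@@]1(C)[C@H](CCC2(C)OCCO2)[C@@H](C)[C@@H](O[Si](C)(C)C(C)(C)C)C[C@@H]1CC(=O)OC(C)(C)C | intermediate
23 | potassium enolate of the trans-decalin 3-oxo-4-carboxylate | C1C[C@@]2(C)[C@H](CCC3(C)OCCO3)[C@@H](C)[C@@H](O[Si](C)(C)C(C)(C)C)C[C@@H]2C(C(=O)OC(C)(C)C)=C1O[K] | intermediate
24 | trans-decalin 3-ketone, C4 with equatorial methyl (H5 face) and axial CO2t-Bu (C20 face) | O=C1CC[C@@]2(C)[C@H](CCC3(C)OCCO3)[C@@H](C)[C@@H](O[Si](C)(C)C(C)(C)C)C[C@@H]2[C@]1(C)C(=O)OC(C)(C)C | intermediate
25 | potassium C2=C3 enolate of 24 | [K]OC1=CC[C@@]2(C)[C@H](CCC3(C)OCCO3)[C@@H](C)[C@@H](O[Si](C)(C)C(C)(C)C)C[C@@H]2[C@]1(C)C(=O)OC(C)(C)C | intermediate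
26 | C2=C3 enol triflate | O=S(=O)(OC1=CC[C@@]2(C)[C@H](CCC3(C)OCCO3)[C@@H](C)[C@@H](O[Si](C)(C)C(C)(C)C)C[C@@H]2[C@]1(C)C(=O)OC(C)(C)C)C(F)(F)F | intermediate
27 | C2=C3 alkene, axial C19 tert-butyl ester | C1=CC[C@@]2(C)[C@H](CCC3(C)OCCO3)[C@@H](C)[C@@H](O[Si](C)(C)C(C)(C)C)C[C@@H]2[C@]1(C)C(=O)OC(C)(C)C | intermediate
28 | C19 primary alcohol | C1=CC[C@@]2(C)[C@H](CCC3(C)OCCO3)[C@@H](C)[C@@H](O[Si](C)(C)C(C)(C)C)C[C@@H]2[C@]1(C)CO | intermediate
29 | C13 methyl ketone | C1=CC[C@@]2(C)[C@H](CCC(C)=O)[C@@H](C)[C@@H](O[Si](C)(C)C(C)(C)C)C[C@@H]2[C@]1(C)CO | intermediate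
30 | tert-butyl diethylphosphonoacetate | CCOP(=O)(CC(=O)OC(C)(C)C)OCC | starting material
31 | sodium salt of 30 | CCOP(=O)([CH-]C(=O)OC(C)(C)C)OCC.[Na+] | intermediate
32 | (13E)-tert-butyl enoate, C19 alcohol | C1=CC[C@@]2(C)[C@H](CC/C(C)=C/C(=O)OC(C)(C)C)[C@@H](C)[C@@H](O[Si](C)(C)C(C)(C)C)C[C@@H]2[C@]1(C)CO | intermediate
33 | C19 aldehyde | C1=CC[C@@]2(C)[C@H](CC/C(C)=C/C(=O)OC(C)(C)C)[C@@H](C)[C@@H](O[Si](C)(C)C(C)(C)C)C[C@@H]2[C@]1(C)C=O | intermediate
34 | 2,3-cis-diol (2-OH equatorial, 3-OH axial, both on the H5 face) | O[C@H]1C[C@@]2(C)[C@H](CC/C(C)=C/C(=O)OC(C)(C)C)[C@@H](C)[C@@H](O[Si](C)(C)C(C)(C)C)C[C@@H]2[C@](C)(C=O)[C@H]1O | intermediate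
35 | 2,3-diacetate | CC(=O)O[C@H]1C[C@@]2(C)[C@H](CC/C(C)=C/C(=O)OC(C)(C)C)[C@@H](C)[C@@H](O[Si](C)(C)C(C)(C)C)C[C@@H]2[C@](C)(C=O)[C@H]1OC(C)=O | intermediate
36 | diacetate with free axial C7 alcohol | CC(=O)O[C@H]1C[C@@]2(C)[C@H](CC/C(C)=C/C(=O)OC(C)(C)C)[C@@H](C)[C@@H](O)C[C@@H]2[C@](C)(C=O)[C@H]1OC(C)=O | intermediate
37 | C7 dichlorophosphate | CC(=O)O[C@H]1C[C@@]2(C)[C@H](CC/C(C)=C/C(=O)OC(C)(C)C)[C@@H](C)[C@@H](OP(=O)(Cl)Cl)C[C@@H]2[C@](C)(C=O)[C@H]1OC(C)=O | intermediate
38 | tert-butyl ester of the target (C7=C8 alkene) | CC(=O)O[C@H]1C[C@@]2(C)[C@H](CC/C(C)=C/C(=O)OC(C)(C)C)C(C)=CC[C@@H]2[C@](C)(C=O)[C@H]1OC(C)=O | intermediate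
39 | trimethylsilyl ester of the target | CC(=O)O[C@H]1C[C@@]2(C)[C@H](CC/C(C)=C/C(=O)O[Si](C)(C)C)C(C)=CC[C@@H]2[C@](C)(C=O)[C@H]1OC(C)=O | intermediate
40 | CNP0273594.1, (2S,3R,4S,5S,9R,10S,13E)-2,3-diacetoxy-19-oxolabda-7,13-dien-15-oic acid | CC(=O)O[C@H]1C[C@@]2(C)[C@H](CC/C(C)=C/C(=O)O)C(C)=CC[C@@H]2[C@](C)(C=O)[C@H]1OC(C)=O | target

Total step count: 23. Longest linear sequence: 21 steps (steps 1–3, 5 and 7–23).

**Steps most likely to fail**

**Step 5.** What may go wrong:
- too little discrimination between the methyl face and the ester-arm face of the dienone;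
- erosion of arm selection;
- proton exchange between enolate and product during the slow methylation.

The fallback sets out from 9 and 11 and splits the coupling into separate events.
- Reagent 11 is transmetallated with ZnCl2 (0.5 equiv) to bis[2-(2-methyl-1,3-dioxolan-2-yl)ethyl]zinc F1.
- F1 is added to 9 under Cu(OTf)2 and a BINOL-derived phosphoramidite in toluene at −25 °C. This is the catalyst family with the closest record on 4,4-disubstituted dienones.
- The resulting alkylzinc dienolate F2 is protonated to the C8-unsubstituted enone F3, at which stage the C10 epimers can be separated.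
- Kinetic deprotonation of F3 with LiN(i-Pr)2 can occur only at C8. It gives the lithium cross-conjugated dienolate F4, which is methylated with 12 anti to the chain.
- The route is rejoined at 14.

**Step 9.** What may go wrong: hydride delivery to the wrong face of C5, or sluggish reduction at the hindered β-carbon. The fallback sets out from 19 and replaces substrate bias by direction from a neighbouring group.
- 1,2-Reduction with LiBH(s-Bu)3 at −78 °C gives the pseudoaxial allylic C7 alcohol F5, with OH on the H5 face.
- Hydroxyl-directed hydrogenation with [Ir(cod)(PCy3)(py)]PF6 under H2 in CH2Cl2 then delivers hydrogen to C5 and C6 from the face of the hydroxyl group.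
- The route is rejoined at 21, so step 10 is skipped.

**Step 22.** What may go wrong: loss of regiocontrol in the elimination (removal of H6 in place of H8), or chloride substitution at C7. The fallback sets out from 36 and goes through the carbonyl level.
- Dess–Martin oxidation gives the C7 ketone F6.
- Tf2O with 2,6-di-tert-butyl-4-methylpyridine in CH2Cl2 converts F6 under equilibrating conditions into the more substituted C7=C8 enol triflate F7.
- Formate reduction with Pd(OAc)2, PPh3, HCO2H and Et3N in DMF removes the triflate.
- The route is rejoined at 38.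

**Further compounds**

F1 | step 5 | bis[2-(2-methyl-1,3-dioxolan-2-yl)ethyl]zinc | CC1(CC[Zn]CCC2(C)OCCO2)OCCO1
F2 | step 5 | alkylzinc dienolate from addition of F1 to 9 | COC(=O)CC[C@@]1(C)[C@H](CCC2(C)OCCO2)C=C(O[Zn]CCC3(C)OCCO3)C=C1
F3 | step 5 | C8-unsubstituted enone (chain cis to C20) | COC(=O)CC[C@@]1(C)[C@H](CCC2(C)OCCO2)CC(=O)C=C1
F4 | step 5 | lithium cross-conjugated dienolate of F3 | COC(=O)CC[C@@]1(C)[C@H](CCC2(C)OCCO2)C=C(O[Li])C=C1
F5 | step 9 | allylic C7 alcohol (OH on the H5 face, C5=C6) | COC(=O)CC[C@@]1(C)[C@H](CCC2(C)OCCO2)[C@@H](C)[C@@H](O)C=C1CC(=O)OC(C)(C)C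
F6 | step 22 | C7 ketone diacetate | CC(=O)O[C@H]1C[C@@]2(C)[C@H](CC/C(C)=C/C(=O)OC(C)(C)C)[C@@H](C)C(=O)C[C@@H]2[C@](C)(C=O)[C@H]1OC(C)=O
F7 | step 22 | C7=C8 enol triflate diacetate | CC(=O)O[C@H]1C[C@@]2(C)[C@H](CC/C(C)=C/C(=O)OC(C)(C)C)C(C)=C(OS(=O)(=O)C(F)(F)F)C[C@@H]2[C@](C)(C=O)[C@H]1OC(C)=O
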